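**Assumptions (one line each)**
- The target SMILES corresponds to the (S)-flavanone (C2 is S). The cinchona catalyst series that delivers S in Step 5 is fixed in a first screen. The configuration must be confirmed by chiral HPLC and optical rotation or CD.
- 3,5-Dibromo-4-methoxybenzaldehyde (1) and 2',4'-dihydroxyacetophenone (7) are commercial. Catalysts and bulk reagents appear in the Conditions lines and are not numbered.

**Retrosynthesis**
1. The C2 stereocentre and the pyranone ring come last, from an enantioselective intramolecular oxa-Michael cyclization of 2'-hydroxychalcone **8**.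
2. Chalcone **8** comes from a Claisen–Schmidt condensation of 2',4'-dihydroxyacetophenone (**7**) with 4-methoxy-3,5-diprenylbenzaldehyde (**6**).
3. Aldehyde **6** comes from the commercial 3,5-dibromo-4-methoxybenzaldehyde (**1**). The aldehyde is masked as a dioxolane so that the two aryl bromides can be converted to aryllithiums and C-prenylated (SN2, linear).
4. Ring order: the aromatic B ring is fully substituted first, then the enone forms (C–C bond), and finally the chromanone ring closes (C–O bond, with the stereocentre).

**Route**

Step 1
Reactants: 1 (3,5-dibromo-4-methoxybenzaldehyde); 2 (ethylene glycol)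
Product: 3 (2-(3,5-dibromo-4-methoxyphenyl)-1,3-dioxolane)
Conditions: p-TsOH·H2O (cat.), PhMe, reflux, Dean–Stark
Reagents that add atoms: ethylene glycol, OCCO (C2H4O2 unit retained in the acetal)
Why: Acid-catalysed acetalisation masks the aldehyde so that it survives the organolithium step; no stereocentre is formed.

Step 2
Reactants: 3; 4 (prenyl bromide, 1-bromo-3-methylbut-2-ene)
Product: 5 (2-[4-methoxy-3,5-bis(3-methylbut-2-en-1-yl)phenyl]-1,3-dioxolane)
Conditions: t-BuLi (4.4 equiv), THF, –78 °C, 30 min; then CuI (0.2 equiv), prenyl bromide (2.6 equiv), –78 °C → rt
Reagents that add atoms: prenyl bromide, CC(C)=CCBr (two prenyl groups retained; Br lost)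
Why: Double Li–Br exchange followed by Cu-catalysed SN2 alkylation gives the linear prenyl arenes (Cu favours α-attack). The excess t-BuLi destroys the t-BuBr formed in the exchange, and no stereocentre is formed.

Step 3
Reactants: 5
Product: 6 (4-methoxy-3,5-bis(3-methylbut-2-en-1-yl)benzaldehyde)
Conditions: 2 M HCl, THF, rt, 3 h
Reagents that add atoms: water, O (the carbonyl oxygen of the aldehyde is derived from water)
Why: Acetal hydrolysis under mild aqueous acid leaves the aryl methyl ether and the trisubstituted prenyl alkenes intact; no stereocentre is formed.

Step 4
Reactants: 6; 7 (2',4'-dihydroxyacetophenone)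
Product: 8 ((E)-1-(2,4-dihydroxyphenyl)-3-[4-methoxy-3,5-bis(3-methylbut-2-en-1-yl)phenyl]prop-2-en-1-one)
Conditions: KOH (50% aq.), EtOH, rt, 48 h; then 1 M HCl to pH ~3, with no heating
Reagents that add atoms: none
Why: Claisen–Schmidt (aldol/E1cB) condensation gives the thermodynamic E-enone; excess base covers the two acidic phenols. The crude chalcone must be purified (chromatography or recrystallisation) to remove any racemic flavanone formed in situ; no stereocentre is formed.

Step 5
Reactants: 8
Product: 9 ((S)-abyssinone IV 4'-OMe ether, (2S)-7-hydroxy-2-[4-methoxy-3,5-bis(3-methylbut-2-en-1-yl)phenyl]chroman-4-one)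
Conditions: quinidine- or quinine-derived cinchona bifunctional thiourea (10–20 mol%, the pseudo-enantiomer that gives the (S)-flavanone), PhMe, rt, 48–72 h; stop at high conversion and avoid basic work-up
Reagents that add atoms: none (isomerisation)
Why: Intramolecular 6-endo oxa-Michael addition. The catalyst's tertiary amine orients the 2'-phenol while the thiourea H-bonds to and activates the enone, so the phenol oxygen attacks one face of the β-carbon. That carbon becomes C2, and the facial selectivity sets the (S) configuration. Mild conditions limit retro-Michael racemisation.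

**Compound list**

| No. | Name | SMILES | Role |
|---|---|---|---|
| 1 | 3,5-Dibromo-4-methoxybenzaldehyde | COc1c(Br)cc(C=O)cc1Br | starting material |
| 2 | Ethylene glycol | OCCO | starting material |
| 3 | 2-(3,5-Dibromo-4-methoxyphenyl)-1,3-dioxolane | COc1c(Br)cc(C2OCCO2)cc1Br | intermediate |
| 4 | Prenyl bromide | CC(C)=CCBr | starting material |
| 5 | 2-[4-Methoxy-3,5-bis(prenyl)phenyl]-1,3-dioxolane | COc1c(CC=C(C)C)cc(C2OCCO2)cc1CC=C(C)C | intermediate |
| 6 | 4-Methoxy-3,5-bis(prenyl)benzaldehyde | COc1c(CC=C(C)C)cc(C=O)cc1CC=C(C)C | intermediate |
| 7 | 2',4'-Dihydroxyacetophenone | CC(=O)c1ccc(O)cc1O | starting material |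
| 8 | (E)-2',4'-Dihydroxy-4-methoxy-3,5-diprenylchalcone | COc1c(CC=C(C)C)cc(/C=C/C(=O)c2ccc(O)cc2O)cc1CC=C(C)C | intermediate |
| 9 | (S)-Abyssinone IV 4'-OMe ether | COc1c(CC=C(C)C)cc([C@@H]2CC(=O)c3ccc(O)cc3O2)cc1CC=C(C)C | target |

**Total steps:** 5.
**Longest linear sequence:** 5 steps (1 → 3 → 5 → 6 → 8 → 9); compound 7 enters in Step 4 directly from the commercial material.

**Three steps most likely to fail**
1. **Step 5 (ee and conversion).** The oxa-Michael is reversible and the flavanone can racemise, so ee may be only moderate.
   - Fallback: change the substrate class to a Scheidt-type alkylidene β-ketoester. Make the 2-hydroxyaryl β-ketoester from 7, condense it with 6, cyclise with the cinchona-thiourea catalyst of the handedness that leads to 9, then decarboxylate.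
   - Alternative fallback: cyclise racemically (NaOAc, EtOH, reflux) and separate the enantiomers by preparative chiral HPLC.
2. **Step 2 (bis-prenylation).** Regioselectivity (SN2 vs SN2′), incomplete dialkylation, and benzylic deprotonation of the product are all risks.
   - Fallback: double allylation of 3 with allyl-Bpin (Pd) or allyl-SnBu3 to give the diallyl arene, which is linear by construction. Then convert to the bis-prenyl compound by cross-metathesis with 2-methylbut-2-ene (Hoveyda–Grubbs II), taking care over allyl-to-propenyl isomerisation.
3. **Step 4 (Claisen–Schmidt with two free phenols).** Yields can be low, and partial racemic flavanone formation contaminates the chalcone.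
   - Fallback: protect 7 as its bis-MOM ether, condense under LiOH/MeOH, then remove MOM with HCl/MeOH to give pure chalcone 8 before Step 5.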